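Assumption: the SMILES is read as the meso diastereomer, in which the two identical halves lie on opposite faces of the central ring and are related by an inversion centre; the compound is achiral, so only relative configuration has to be controlled. Diol 13 is drawn in its open form; reversible internal hemiketal formation with the ring ketones is expected and does not affect step 9.

Numbering used throughout: 1 but-2-yne-1,4-diol; 2 chlorotriisopropylsilane; 3 mono-silylated diol; 4 1,2,4,5-tetramethoxybenzene; 5 bis(chloromethyl) arene; 6 bis-ether arene; 7 dimethoxyquinone; 8 dihydroxyquinone; 9 N-iodosuccinimide; 10 mono-spiro intermediate; 11 dispiro tetraone bis(vinyl iodide); 12 bis-methyl tetraone; 13 diol; 14 dialdehyde; 15 mono-bridged intermediate; 16 target.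

## Analysis of the target

Compound 16 (C18H16O8) is a pentacyclic cage built on a central cyclohexane, ring A. Going round ring A the carbons are quaternary carbon (Cq), ketone, tertiary carbinol, and the same three again, so ring A carries no hydrogen at all. On each face a three-carbon enone bridge, Cβ=Cα(CH3)–C(=O), joins one Cq to the carbinol carbon two positions away; this gives two cyclohexenones (rings B and B′), each a bicyclo[3.3.1]nonane with ring A. Each Cq and its Cβ are also tied through CH2–O–CH2 into an oxolane (rings C and C′). There are four stereocentres, all fully substituted: within each half the bridge locks Cq and its carbinol carbon cis, and the two halves sit on opposite faces of ring A. Each carbinol is a tertiary α-ketol flanked by two carbonyl groups, so base can trigger retro-benzoin cleavage, 1,2-acyl shifts or retro-Claisen opening. The difficulty lies in six contiguous fully substituted ring carbons, two all-carbon quaternary centres each bonded to a tetrasubstituted alkene carbon, and a trans relationship between two remote Cq atoms that no ring enforces. The strategy rests on two features. Ring A has the oxygenation pattern of a 2,5-dihydroxy-1,4-benzoquinone with carbon at C3 and C6 (as in 8). Each Cq–Cβ bond leads to an alkene whose carbonyl-bearing substituent is cis to Cq and whose methyl is cis to the oxolane CH2, which is the result of anti addition of a carbon nucleophile and an electrophile across the triple bond of a unit derived from 1.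

## Retrosynthetic reasoning

16 to 14. The two bonds between each enone carbonyl carbon and its carbinol carbon are cut. This is the only C–C bond of 16 that is a plain carbonyl-addition retron (a tertiary α-hydroxy ketone), and cutting it twice opens rings B and B′, removes two of the four stereocentres and turns ring A into a tetraone. Dialdehyde 14 is an isomer of 16, so the forward step needs only a catalyst that makes the aldehyde carbon nucleophilic. It must attack the ketone one carbon removed from Cq (six-membered, bridged closure), not the adjacent one.

14 to 13 to 12. The aldehydes are traced to primary allylic alcohols and these to triisopropylsilyl ethers. An enal would not survive the electrophilic cyclisation or the cross-coupling, whereas the silyl ether is inert to both and to the oxidative unveiling of the quinone.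

12 to 11. The two C(sp2)–CH3 bonds are cut back to C–I bonds. The methyl groups sit where the electrophile of an anti addition ends up, and iodine is the electrophile that can later be exchanged for carbon with retention of alkene geometry.

11 to 8 and 9 (key disconnection). The two Cq–Cβ bonds and the two C–I bonds are cut. In 11 each Cq lies between two ring A carbonyls, so in the reverse sense it is the enol carbon of a vinylogous acid. The disconnection removes both quaternary centres, both oxolanes and both alkene geometries at once and returns a flat, achiral, symmetrical quinone. The forward step must close each ring 5-exo-dig through carbon, anti to iodine, and must do so twice.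

8 to 7 to 6. The enol hydroxyls are traced to methyl vinylogous esters and the quinone to a tetramethoxyarene. The acidic, oxidising hydroxyquinone cannot be carried through alkylation chemistry, while the arene 6 can.

6 to 5 and 3. The two benzylic C–O bonds are cut. This is a convergent ether synthesis that joins the aromatic core to an alcohol already containing the alkyne and the masked hydroxymethyl group.

5 to 4, and 3 to 1 and 2. The two benzylic C–C bonds of 5 go back to the only two free positions of 4. Alcohol 3 is the mono-silyl ether of the symmetrical diol 1.

## Alternatives that were turned down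

Alternative 1: The disconnection works on a bis-deoxy cage A2, which has C–H where 16 has C–OH. The Cq–Cβ bonds are cut back to an ester carbonyl, and the Cα–Cβ bonds to a ketone plus the CH2 of a propanoyl group. This leads to the cyclohexane-1,4-dione A1, carrying two propanoyl groups and two CH2–O–CH2–CO2CH3 arms (methyl ester assumed). In the forward key step a potassium silylamide base would make each ring α-carbon acylate its tethered ester to a spiro-oxolan-3-one; after a protic quench the propanoyl methylene would condense with the new ketone and lose water, closing two oxolanes and two cyclohexenones.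
- In its favour: four C–C bonds and four rings form in one operation, the methyl arrives inside the propanoyl group, the enone geometry is ring-enforced, and no halogen, tin, palladium or tetraone is involved. On these points it is stronger than the chosen route, which needs four operations after its key step.
- Against it: A1 is a saturated ring with four epimerisable stereocentres and two kinds of acyl appendage, and is longer to assemble than flat 8. The first acylation gives a β-diketone with no acidic hydrogen between the carbonyls, so nothing pulls the equilibrium forward, and the enolate that must react carries a β-alkoxy leaving group.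
- The decisive point: A2 still lacks both tertiary hydroxyls. They would have to be introduced at bridgehead carbons of a bicyclo[3.3.1]nonane, where enolisation is geometrically hampered. The chosen strategy carries these oxygens from the start as the quinone hydroxyls and needs no C–H oxidation.

Alternative 2: Three bonds per half are cut (Cq–Cβ, Cα–carbonyl and carbonyl–C(O)) in a fused isomer of the cage, A4, in which each cyclopentenone is fused to an oxolane and to ring A. The precursor is the quinone bis(silyl enol ether) A3 with two but-2-ynyl ether arms. In the forward key step a cobalt-mediated [2+2+1] cycloaddition (Pauson–Khand) would combine each alkyne, the adjacent quinone C=C and one carbonyl ligand; a later 1,2-acyl shift (α-ketol rearrangement) would expand each cyclopentenone into the bridged cyclohexenone.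
- In its favour: A3 is as short to make as 8, the methyl and the enone carbonyl arrive in the key step with the right regiochemistry, and no iodine, tin or late oxidation is needed. It is stronger in step economy.
- Against it: the alkene partner is a tetrasubstituted, electron-poor, oxygenated quinone double bond, the least willing class of alkene for this cycloaddition. Each event must create two adjacent fully substituted carbons, the quinone can oxidise low-valent cobalt, and the ring expansion must run twice in the right direction. The anti relationship across ring A is as uncontrolled as the trans relationship in the chosen route.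
- Comparison: the chosen strategy uses the same quinone ring in its natural polarity, the enol carbon as nucleophile, at the price of about three more steps.

Alternative 3: In the bis(methoxymethyl) ether A6 of 16 the Cq–Cβ bonds and the enone-carbonyl–carbinol bonds are cut. The precursor A5 is a cyclohexane-1,4-dione with an acetal-protected oxygen on each α′-carbon and, on each α-carbon, a CH2–O–CH2 arm ending in a β-chloro-α-methyl acrylic phenyl ester. In the forward key step a lithium silylamide base would make the α-carbon add to the chloro-enoate and expel chloride (oxolane), after which the α′-enolate would attack the phenyl ester (cyclohexenone).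
- In its favour: every atom and oxidation state of 16 is in place after the key step and only acetal cleavage remains, with no late redox or cross-coupling. It is clearly stronger than the chosen route in what follows the key step.
- Against it: A5 needs a long synthesis (four stereocentres, two geometrically defined chloro-enoates). The first enolate has the arm oxygen in the β-position and can eliminate, enolisation must switch from α to α′ in the right order, and the ring-closing acylation gives a non-enolisable bridgehead β-diketone with no deprotonation to drive it. The trans relationship of the halves is again unbiased.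
- Comparison: the chosen strategy puts its risk into one step on a symmetrical precursor reached in five steps, and sets the alkene geometry by mechanism rather than by a pre-built tether.

Key step: step 6

## Route

Step 1
Reactants: 1 but-2-yne-1,4-diol; 2 chlorotriisopropylsilane
Product: 3 4-[(triisopropylsilyl)oxy]but-2-yn-1-ol
Conditions: 1 (3 equiv), NaH (1 equiv), THF, 0 °C; then 2 (1 equiv), rt
Reagents that add atoms: chlorotriisopropylsilane (2), CC(C)[Si](Cl)(C(C)C)C(C)C
Why: Monosilylation of a symmetrical diol through its monosodium alkoxide; the excess of cheap 1 suppresses the bis-ether and is removed with water.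

Step 2
Reactants: 4 1,2,4,5-tetramethoxybenzene
Product: 5 1,4-bis(chloromethyl)-2,3,5,6-tetramethoxybenzene
Conditions: (CH2O)n, HCl (g), conc. HCl, 1,4-dioxane, rt to 50 °C
Reagents that add atoms: paraformaldehyde (as formaldehyde), C=O; hydrogen chloride, Cl
Why: Blanc chloromethylation of an electron-rich arene; the only two free positions are para to each other and each is flanked by two methoxy groups, so twofold substitution can give only the 1,4-isomer.

Step 3
Reactants: 5 1,4-bis(chloromethyl)-2,3,5,6-tetramethoxybenzene; 3 4-[(triisopropylsilyl)oxy]but-2-yn-1-ol
Product: 6 1,4-bis({4-[(triisopropylsilyl)oxy]but-2-yn-1-yl}oxymethyl)-2,3,5,6-tetramethoxybenzene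
Conditions: 3 (2.4 equiv), NaH, n-Bu4NI (cat.), THF/DMF, 0 °C to rt
Reagents that add atoms: none
Why: Williamson ether synthesis with a reactive benzylic chloride and a primary propargylic alkoxide; the linear alkyne keeps the silyl group out of reach of the alkoxide, so no silyl migration is expected.

Step 4
Reactants: 6 1,4-bis({4-[(triisopropylsilyl)oxy]but-2-yn-1-yl}oxymethyl)-2,3,5,6-tetramethoxybenzene
Product: 7 2,5-dimethoxy-3,6-bis({4-[(triisopropylsilyl)oxy]but-2-yn-1-yl}oxymethyl)-1,4-benzoquinone
Conditions: (NH4)2Ce(NO3)6 (2.5 equiv), MeCN/H2O, 0 °C, 20 min
Reagents that add atoms: water, O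
Why: Oxidative demethylation of a 1,2,4,5-tetramethoxyarene by tetravalent cerium, which is known to favour the para-quinone with two methoxy groups retained. Water should capture the arene radical cation at a methoxy-bearing carbon faster than the benzylic ether is oxidised, and the alkynes and the primary triisopropylsilyl ethers should tolerate the short cold exposure.

Step 5
Reactants: 7 2,5-dimethoxy-3,6-bis({4-[(triisopropylsilyl)oxy]but-2-yn-1-yl}oxymethyl)-1,4-benzoquinone
Product: 8 2,5-dihydroxy-3,6-bis({4-[(triisopropylsilyl)oxy]but-2-yn-1-yl}oxymethyl)-1,4-benzoquinone
Conditions: LiOH (aq.), THF, 0 °C; then cold dil. HCl to pH 3; used at once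
Reagents that add atoms: lithium hydroxide, [Li+].[OH-]
Why: Saponification of the two vinylogous methyl esters by addition–elimination of hydroxide at the methoxy-bearing ring carbons, a standard route to 2,5-dihydroxyquinones. Low temperature, the stabilised dianion and immediate use are chosen to limit β-elimination of the side-chain alkoxide from this 2-(alkoxymethyl)-1,3-dicarbonyl system.

Step 6
Reactants: 8 2,5-dihydroxy-3,6-bis({4-[(triisopropylsilyl)oxy]but-2-yn-1-yl}oxymethyl)-1,4-benzoquinone; 9 N-iodosuccinimide
Product: 11 trans-(4Z,12Z)-4,12-bis{1-iodo-2-[(triisopropylsilyl)oxy]ethylidene}-2,10-dioxadispiro[4.2.4.2]tetradecane-6,7,13,14-tetrone, via mono-spiro hydroxy-enetrione 10 (not isolated)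
Conditions: 9 (2.3 equiv), MeCN, 4 Å MS, dark, −20 °C to rt; trans isomer separated by crystallisation or chromatography
Reagents that add atoms: N-iodosuccinimide (9), O=C1CCC(=O)N1I
Why: 9 hands its electrophilic iodine to a triple bond of 8 (directly, or by way of reversible iodination of the enol carbon, which is itself an iodine donor), and the enol carbon of the vinylogous acid attacks the activated alkyne on the face opposite iodine while its O–H proton goes to succinimide. The closest known reaction type is the iodocarbocyclisation (iodo-Conia-ene reaction) of 1,3-dicarbonyl compounds bearing a pent-4-ynyl-type chain, which gives (iodoalkylidene)cyclopentanes by anti addition. Each oxolane closes 5-exo-dig through the CH2–O–CH2 tether; 6-endo-dig attack on the far alkyne carbon has the poorer trajectory, and attack through oxygen would need a seven-membered ring. Anti addition fixes both alkene geometries: iodine ends cis to the oxolane CH2 and the CH2OSi group cis to the new quaternary carbon (Z), which is what rings B and B′ require later. The first closure gives racemic 10, whose remaining hydroxy-enone is still the enol of a 1,3-diketone and should cyclise in the same way. The two spiro stereocentres form one after the other, and the second is set against the first only by weak 1,4-induction across a nearly flat ring, the bulky iodoalkylidene arm of the first oxolane screening its own face; the trans (centrosymmetric) isomer 11 should be favoured only modestly and has to be freed from the cis isomer. The selectivities needed are C- over O-cyclisation and exo over endo closure, both secured by the tether length, and twofold reaction, secured by the second enol staying acidic and nucleophilic after the first event.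

Step 7
Reactants: 11 trans-(4Z,12Z)-4,12-bis{1-iodo-2-[(triisopropylsilyl)oxy]ethylidene}-2,10-dioxadispiro[4.2.4.2]tetradecane-6,7,13,14-tetrone
Product: 12 trans-(4E,12E)-4,12-bis{1-[(triisopropylsilyl)oxy]propan-2-ylidene}-2,10-dioxadispiro[4.2.4.2]tetradecane-6,7,13,14-tetrone
Conditions: Me4Sn (6 equiv), Pd2(dba)3 (5 mol %), AsPh3 (20 mol %), CuI (20 mol %), NMP, 50 °C, sealed tube
Reagents that add atoms: tetramethylstannane, C[Sn](C)(C)C
Why: Stille coupling of a vinyl iodide with retention of alkene geometry under neutral conditions, which the non-enolisable, nucleophile-sensitive tetraone should tolerate. The arsine ligand and CuI are chosen because they speed transmetalation and are less nucleophilic toward strained 1,2-diketones than triarylphosphines.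

Step 8
Reactants: 12 trans-(4E,12E)-4,12-bis{1-[(triisopropylsilyl)oxy]propan-2-ylidene}-2,10-dioxadispiro[4.2.4.2]tetradecane-6,7,13,14-tetrone
Product: 13 trans-(4E,12E)-4,12-bis(1-hydroxypropan-2-ylidene)-2,10-dioxadispiro[4.2.4.2]tetradecane-6,7,13,14-tetrone
Conditions: HF·pyridine, THF/pyridine, 0 °C to rt
Reagents that add atoms: none
Why: Acidic fluoride cleavage of the primary silyl ethers; basic fluoride sources are avoided because alkoxides could open the non-enolisable 1,3-diketone units by retro-Claisen cleavage.

Step 9
Reactants: 13 trans-(4E,12E)-4,12-bis(1-hydroxypropan-2-ylidene)-2,10-dioxadispiro[4.2.4.2]tetradecane-6,7,13,14-tetrone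
Product: 14 trans-(2E,2′E)-2,2′-(6,7,13,14-tetraoxo-2,10-dioxadispiro[4.2.4.2]tetradecane-4,12-diylidene)dipropanal
Conditions: Dess–Martin periodinane (2.6 equiv), CH2Cl2, 0 °C to rt
Reagents that add atoms: none
Why: Dess–Martin oxidation of primary allylic alcohols to enals under non-basic conditions; any internal hemiketal is in equilibrium with the open alcohol and has no oxidisable C–H of its own.

Step 10
Reactants: 14 trans-(2E,2′E)-2,2′-(6,7,13,14-tetraoxo-2,10-dioxadispiro[4.2.4.2]tetradecane-4,12-diylidene)dipropanal
Product: 16 CNP0299498.2 (centrosymmetric cage bis-α-ketol), via mono-bridged ketol aldehyde 15 (not isolated)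
Conditions: 2-(pentafluorophenyl)-6,7-dihydro-5H-pyrrolo[2,1-c][1,2,4]triazol-2-ium tetrafluoroborate (20 mol %), Et3N (20 mol %), THF, rt
Reagents that add atoms: none
Why: Intramolecular crossed aldehyde–ketone benzoin reaction: the carbene turns each formyl carbon into an acyl anion equivalent that adds to a ring A ketone, closing rings B and B′ as six-membered bridged rings. With its arm axial, the formyl carbon lies above the carbonyl one carbon removed from the spiro centre, and it can reach only the face on which the arm stands, which sets each carbinol centre cis to its own spiro carbon; the trans relationship of the halves is inherited from 11. After the first closure the second arm should prefer the remaining 1,2-diketone carbonyl over the hindered ketone that now lies between two fully substituted carbons, which leads to 16.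

## Compound list

1 | but-2-yne-1,4-diol | OCC#CCO | starting material
2 | chlorotriisopropylsilane | CC(C)[Si](Cl)(C(C)C)C(C)C | starting material
3 | 4-[(triisopropylsilyl)oxy]but-2-yn-1-ol | OCC#CCO[Si](C(C)C)(C(C)C)C(C)C | intermediate
4 | 1,2,4,5-tetramethoxybenzene | COc1cc(OC)c(OC)cc1OC | starting material
5 | 1,4-bis(chloromethyl)-2,3,5,6-tetramethoxybenzene | COc1c(CCl)c(OC)c(OC)c(CCl)c1OC | intermediate
6 | 1,4-bis({4-[(triisopropylsilyl)oxy]but-2-yn-1-yl}oxymethyl)-2,3,5,6-tetramethoxybenzene | COc1c(COCC#CCO[Si](C(C)C)(C(C)C)C(C)C)c(OC)c(OC)c(COCC#CCO[Si](C(C)C)(C(C)C)C(C)C)c1OC | intermediate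
7 | 2,5-dimethoxy-3,6-bis({4-[(triisopropylsilyl)oxy]but-2-yn-1-yl}oxymethyl)-1,4-benzoquinone | COC1=C(COCC#CCO[Si](C(C)C)(C(C)C)C(C)C)C(=O)C(OC)=C(COCC#CCO[Si](C(C)C)(C(C)C)C(C)C)C1=O | intermediate
8 | 2,5-dihydroxy-3,6-bis({4-[(triisopropylsilyl)oxy]but-2-yn-1-yl}oxymethyl)-1,4-benzoquinone | OC1=C(COCC#CCO[Si](C(C)C)(C(C)C)C(C)C)C(=O)C(O)=C(COCC#CCO[Si](C(C)C)(C(C)C)C(C)C)C1=O | intermediate
9 | N-iodosuccinimide | O=C1CCC(=O)N1I | starting material
10 | mono-spiro hydroxy-enetrione: 9-hydroxy-4-{(Z)-1-iodo-2-[(triisopropylsilyl)oxy]ethylidene}-8-({4-[(triisopropylsilyl)oxy]but-2-yn-1-yl}oxymethyl)-2-oxaspiro[4.5]dec-8-ene-6,7,10-trione (racemic, one enantiomer drawn) | CC(C)[Si](C(C)C)(C(C)C)OC/C(I)=C1/COC[C@]12C(=O)C(=O)C(COCC#CCO[Si](C(C)C)(C(C)C)C(C)C)=C(O)C2=O | intermediate (not isolated)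
11 | trans-(4Z,12Z)-4,12-bis{1-iodo-2-[(triisopropylsilyl)oxy]ethylidene}-2,10-dioxadispiro[4.2.4.2]tetradecane-6,7,13,14-tetrone | CC(C)[Si](C(C)C)(C(C)C)OC/C(I)=C1/COC[C@]12C(=O)C(=O)[C@]3(COC/C3=C(I)/CO[Si](C(C)C)(C(C)C)C(C)C)C(=O)C2=O | intermediate
12 | trans-(4E,12E)-4,12-bis{1-[(triisopropylsilyl)oxy]propan-2-ylidene}-2,10-dioxadispiro[4.2.4.2]tetradecane-6,7,13,14-tetrone | CC(C)[Si](C(C)C)(C(C)C)OC/C(C)=C1/COC[C@]12C(=O)C(=O)[C@]3(COC/C3=C(C)/CO[Si](C(C)C)(C(C)C)C(C)C)C(=O)C2=O | intermediate
13 | trans-(4E,12E)-4,12-bis(1-hydroxypropan-2-ylidene)-2,10-dioxadispiro[4.2.4.2]tetradecane-6,7,13,14-tetrone | OC/C(C)=C1/COC[C@]12C(=O)C(=O)[C@]3(COC/C3=C(C)/CO)C(=O)C2=O | intermediate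
14 | trans-(2E,2′E)-2,2′-(6,7,13,14-tetraoxo-2,10-dioxadispiro[4.2.4.2]tetradecane-4,12-diylidene)dipropanal | O=C/C(C)=C1/COC[C@]12C(=O)C(=O)[C@]3(COC/C3=C(C)/C=O)C(=O)C2=O | intermediate
15 | mono-bridged ketol aldehyde: one enone bridge closed between a spiro carbon and the carbinol carbon two positions away, the other arm still an (E)-enal (racemic, one enantiomer drawn) | CC1=C2COC[C@]23C(=O)[C@](O)(C1=O)[C@]1(COC/C1=C(C)/C=O)C(=O)C3=O | intermediate (not isolated)
16 | CNP0299498.2, centrosymmetric cage: ring A with two spiro-fused oxolanes and two methyl-enone bridges on opposite faces, each tertiary OH anti to the bridge at its carbon | CC1=C2COC[C@]23C(=O)[C@](O)(C1=O)[C@@]12COCC1=C(C)C(=O)[C@]3(O)C2=O | target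

## Step count and least certain steps

Total: 10 steps. Longest linear sequence: 9 steps (from 4 through steps 2 to 10; the branch from 1 through step 1 and steps 3 to 10 is equally long).

Step 6 (key step). The most likely failure is that iodine is delivered to the enol carbon and stays there, because the triple bond carries an electron-withdrawing ether on each side and is slow to accept iodonium; the cis-dispiro isomer will in any case form alongside the trans one. The fallback sets out from 8 and returns at 11. 8 would be treated with 9 at −40 °C in CH2Cl2 so that both enol carbons are iodinated without cyclisation, giving 3,6-diiodo-3,6-bis({4-[(triisopropylsilyl)oxy]but-2-yn-1-yl}oxymethyl)cyclohexane-1,2,4,5-tetrone F1 (cis/trans mixture, both usable). F1 would then be closed by iodine-atom-transfer radical cyclisation ((Bu3Sn)2 (cat.), visible light, benzene). Homolysis of each C–I bond gives a radical flanked by two carbonyls that closes 5-exo-dig onto the alkyne. The vinyl radical takes iodine from a further C–I bond on the side away from the new quaternary carbon, which should give the same alkene geometry as the ionic path; the trans isomer 11 is again separated.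

Step 10. The most likely failure is closure at the wrong distance: the acyl anion equivalent may add to the carbonyl directly next to its spiro carbon (five-membered, fused) instead of the one beyond it, and the carbene can also be held back by reversible addition to the strained 1,2-diketones. The fallback sets out from 14 and returns at 16. The fused product, the anti-bis(hydroxycyclopentenone) isomer of 16 F2, in which each cyclopentenone is fused to an oxolane and to ring A, would be isolated. It would then be isomerised by α-ketol rearrangement (DBU, toluene, 60 °C, or Al(OtBu)3). A 1,2-shift of each acyl group from its carbinol carbon to the neighbouring ring carbonyl turns the strained bicyclo[3.3.0]octenone into the bridged cyclohexenone. The acyl group migrates across the face it already occupies, so the configuration of 16 should result.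

Step 7. The most likely failure is slow oxidative addition and methyl transfer at the hindered, unactivated tetrasubstituted vinyl iodide, with degradation of the 1,2-diketones by the zerovalent palladium–ligand system and protodeiodination during prolonged heating. The fallback sets out from 11 and returns at 14 by reordering the steps. 11 would be desilylated (HF·pyridine) to trans-(4Z,12Z)-4,12-bis(2-hydroxy-1-iodoethylidene)-2,10-dioxadispiro[4.2.4.2]tetradecane-6,7,13,14-tetrone F3 and oxidised with Dess–Martin periodinane to the bis(α-iodo enal) F4. The C–I bond, now activated by the conjugated formyl group, would be methylated with Me4Sn (Pd2(dba)3, AsPh3, CuI, NMP) at room temperature to give 14.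

Step 5. The most likely failure is loss of the side chains: the tetrahedral hydroxide adduct or the product enolate can expel the propargylic alkoxide by β-elimination toward a quinone methide, which water then captures. The fallback sets out from 3 and returns at 8, and uses the same elimination constructively. Purchased 2,5-dihydroxy-1,4-benzoquinone F5 would be converted by a twofold Mannich reaction (aqueous formaldehyde, Me2NH, EtOH) into 3,6-bis[(dimethylamino)methyl]-2,5-dihydroxy-1,4-benzoquinone F6. F6 would be heated with an excess of 3 in toluene under a stream of nitrogen, so that dimethylamine leaves through the quinone methide and 3 adds in its place, giving 8 without any hydroxide.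

Step 2. The most likely failure is Friedel–Crafts self-condensation of the very reactive benzylic chloride with unreacted arene to diarylmethanes, together with incomplete second substitution. The fallback sets out from 4 (and 3) and returns at 6. Twofold ortho-lithiation of 4 (n-BuLi, TMEDA, THF) and quench with DMF would give 2,3,5,6-tetramethoxyterephthalaldehyde F7, and NaBH4 would reduce it to (2,3,5,6-tetramethoxy-1,4-phenylene)dimethanol F8. Alcohol 3 would be converted (CBr4, PPh3) into (4-bromobut-2-yn-1-yl)oxytriisopropylsilane F9, and the dialkoxide of F8 (NaH, THF/DMF) would be alkylated with F9 to give 6.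

## Further compounds

F1 | step 6 | 3,6-diiodo-3,6-bis({4-[(triisopropylsilyl)oxy]but-2-yn-1-yl}oxymethyl)cyclohexane-1,2,4,5-tetrone (cis/trans mixture) | O=C1C(=O)C(I)(COCC#CCO[Si](C(C)C)(C(C)C)C(C)C)C(=O)C(=O)C1(I)COCC#CCO[Si](C(C)C)(C(C)C)C(C)C
F2 | step 10 | anti-bis(hydroxycyclopentenone) isomer of 16, each cyclopentenone fused to an oxolane and to ring A | CC1=C2COC[C@]23[C@](O)(C1=O)C(=O)[C@@]12COCC1=C(C)C(=O)[C@@]2(O)C3=O
F3 | step 7 | trans-(4Z,12Z)-4,12-bis(2-hydroxy-1-iodoethylidene)-2,10-dioxadispiro[4.2.4.2]tetradecane-6,7,13,14-tetrone | OC/C(I)=C1/COC[C@]12C(=O)C(=O)[C@]3(COC/C3=C(I)/CO)C(=O)C2=O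
F4 | step 7 | trans-bis(α-iodo enal): 2,2′-(6,7,13,14-tetraoxo-2,10-dioxadispiro[4.2.4.2]tetradecane-4,12-diylidene)bis(2-iodoacetaldehyde), formyl cis to the spiro carbon | O=C/C(I)=C1/COC[C@]12C(=O)C(=O)[C@]3(COC/C3=C(I)/C=O)C(=O)C2=O
F5 | step 5 | 2,5-dihydroxy-1,4-benzoquinone | OC1=CC(=O)C(O)=CC1=O
F6 | step 5 | 3,6-bis[(dimethylamino)methyl]-2,5-dihydroxy-1,4-benzoquinone | CN(C)CC1=C(O)C(=O)C(CN(C)C)=C(O)C1=O
F7 | step 2 | 2,3,5,6-tetramethoxyterephthalaldehyde | COc1c(C=O)c(OC)c(OC)c(C=O)c1OC
F8 | step 2 | (2,3,5,6-tetramethoxy-1,4-phenylene)dimethanol | COc1c(CO)c(OC)c(OC)c(CO)c1OC
F9 | step 2 | (4-bromobut-2-yn-1-yl)oxytriisopropylsilane | BrCC#CCO[Si](C(C)C)(C(C)C)C(C)C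
A1 | alternative 1 | 2,5-dipropanoyl-3,6-bis[(2-methoxy-2-oxoethoxy)methyl]cyclohexane-1,4-dione (diastereomer mixture, methyl ester assumed) | CCC(=O)C1C(=O)C(COCC(=O)OC)C(C(=O)CC)C(=O)C1COCC(=O)OC
A2 | alternative 1 | bis-deoxy cage with two bridgehead C–H bonds in place of the two hydroxyls of 16 | CC1=C2COC[C@]23C(=O)[C@H](C1=O)[C@@]12COCC1=C(C)C(=O)[C@@H]3C2=O
A3 | alternative 2 | 2,5-bis[(tert-butyldimethylsilyl)oxy]-3,6-bis[(but-2-yn-1-yloxy)methyl]-1,4-benzoquinone | CC#CCOCC1=C(O[Si](C)(C)C(C)(C)C)C(=O)C(COCC#CC)=C(O[Si](C)(C)C(C)(C)C)C1=O
A4 | alternative 2 | anti bis(cyclopentenone) adduct, each cyclopentenone fused to an oxolane and to the central dione ring, bis(silyl ether) | CC1=C2COC[C@]23[C@](O[Si](C)(C)C(C)(C)C)(C1=O)C(=O)[C@@]12COCC1=C(C)C(=O)[C@@]2(O[Si](C)(C)C(C)(C)C)C3=O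
A5 | alternative 3 | 2,5-bis(methoxymethoxy)cyclohexane-1,4-dione bearing at C3 and C6 a CH2–O–CH2–C(Cl)=C(CH3)–CO2Ph arm, chlorine cis to the ester (diastereomer mixture) | COCOC1C(=O)C(COC/C(Cl)=C(\C)C(=O)Oc2ccccc2)C(OCOC)C(=O)C1COC/C(Cl)=C(\C)C(=O)Oc1ccccc1
A6 | alternative 3 | bis(methoxymethyl) ether of 16 | CC1=C2COC[C@]23C(=O)[C@](OCOC)(C1=O)[C@@]12COCC1=C(C)C(=O)[C@]3(OCOC)C2=O
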